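**Retrosynthetic overview**
1. Feature: ring A (C1'–C6') carries the contiguous oxygen triad O2'/O3'/O4'. Only the central O3' is acylated and both neighbours are free. C3' is the one ring-A carbon between two free OH groups, the central carbon of a masked 1,3-diketone C2'–C3'–C4'.
2. Key disconnection: the C3'–O3' bond, cut with the whole (S)-2-methylbutanoyloxy group attached, giving unprotected cardamonin (C3'–H) and bis[(S)-2-methylbutanoyl] peroxide. Oxygen, acyl group and stereocentre arrive as one piece, so no free pyrogallol, regioselective esterification or protecting group is needed.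
3. Cardamonin comes from Claisen–Schmidt condensation (Cα=Cβ) of 2',4'-dihydroxy-6'-methoxyacetophenone with benzaldehyde. The peroxide comes from (S)-2-methylbutanoic acid (chiral pool, sole stereocentre) and H2O2.
4. Rings: none is formed, since both benzene rings are bought. Order of bond formation: enone C=C, O–O reagent, then C3'–O3'.

Key step: step 3

Assumption: chalcone locants are used (C1' acyl-bearing, C2' chelated OH, C3' acyloxy, C4' OH, C5' H, C6' OMe), and the stereocentre reads (S) from the SMILES, so commercial (S)-2-methylbutanoic acid of high enantiomeric purity supplies it.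

**Step 1**
Reactants: 1 2',4'-dihydroxy-6'-methoxyacetophenone; 2 benzaldehyde
Product: 4 cardamonin [(E)-1-(2,4-dihydroxy-6-methoxyphenyl)-3-phenylprop-2-en-1-one], via aldol adduct 3 (not isolated)
Conditions: KOH (50% aq., excess), EtOH, 0 °C → rt, N2; then cold 2 M HCl to pH 4–5
Reagents that add atoms: none
Why: Claisen–Schmidt condensation, in which the methyl ketone enolate of 1 adds to non-enolisable 2, E1cB loss of water from 3 gives the conjugated (E)-enone under thermodynamic control, and the strongly basic medium holds the product as the open chalcone phenoxide rather than the flavanone.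

**Step 2**
Reactants: 5 (S)-2-methylbutanoic acid (2 equiv)
Product: 8 bis[(S)-2-methylbutanoyl] peroxide, via O-acylisourea 6 (not isolated), via (S)-2-methylperoxybutanoic acid 7 (not isolated)
Conditions: DCC (2.1 equiv), 30% aq. H2O2 (1.1 equiv), DMAP (5 mol %), CH2Cl2, −15 → 0 °C; cold filtration and cold aqueous washes; kept as a titrated dilute CH2Cl2 solution at −30 °C, never concentrated, no silica
Reagents that add atoms: hydrogen peroxide, OO
Why: Carbodiimide-mediated double acylation of hydrogen peroxide, a known preparation of aliphatic diacyl peroxides, in which 5 is activated as 6, perhydrolysed to 7 and 7 is acylated by a second 6, while no bond to the stereocentre is touched and no enolising base is present, so the (S) configuration is carried over in both halves.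

**Step 3**
Reactants: 4 cardamonin; 8 bis[(S)-2-methylbutanoyl] peroxide
Product: 11 target [(E)-2',4'-dihydroxy-6'-methoxy-3'-((S)-2-methylbutanoyloxy)chalcone], via caesium 4'-phenoxide 9 (not isolated), via 3'-acyloxy dienone 10 (not isolated)
Conditions: Cs2CO3 (2.2 equiv), MeCN, rt → −20 °C; then 8 (1.05 equiv, cold CH2Cl2 solution), −20 → 0 °C, dark, N2; cold 1 M HCl to pH 4
Reagents that add atoms: none
Why: Proposed new method: Cs2CO3 removes the most acidic proton of 4 (4'-OH, para to the ketone), and the carbon terminus C3' of the resulting enolate-like phenoxide 9 attacks one peroxide oxygen of 8 in an SN2-type displacement of (S)-2-methylbutanoate (O4' attack on the O–O bond followed by a [3,3] shift of the aryl perester would lead to the same compound), giving dienone 10, which re-aromatises by tautomerisation to 11, so that the C3'–O3' bond and the complete chiral ester are installed in one operation on the unprotected chalcone. The closest known reaction types are the Elbs persulfate oxidation (phenoxide carbon attacks a peroxide oxygen), the ortho-benzoyloxylation of phenols with dibenzoyl peroxide and the α-acyloxylation of 1,3-dicarbonyl enolates with diacyl peroxides; what is new is the transfer of an α-branched alkanoyloxy group to an acylphloroglucinol-type chalcone. No ring is closed and no lasting stereocentre is made: the sp3 centre C3' of 10 is erased on tautomerisation, and the (S) centre is a spectator that sees no bond change and no base able to enolise an ester at or below 0 °C. Site selectivity (C3' over C5', C1' being blocked) is needed and should come from the 2'-OH···O=C chelate, which fixes the C1'=C2' enol and leaves O4'–C4'=C3' as the reactive enolate, the same bias that sends base-mediated C-alkylation and Claisen rearrangements of 2,4-dihydroxyaryl ketones to the carbon between the two oxygens. Chemoselectivity (O–O over acyl C=O attack, ring over enone, single over double oxidation) should come from the soft delocalised nucleophile and the α-branch that shields the acyl carbon, from the electrophilic character of the oxidant towards an electron-poor alkene, and from the deactivating acyloxy group together with a near-stoichiometric charge of 8. Acyl migration is not expected to erode the result, since the 3'-ester is the isomer that keeps both the chelated 2'-OH and the ketone-conjugated 4'-OH free.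

**Compound list**
1 | 2',4'-dihydroxy-6'-methoxyacetophenone | CC(=O)c1c(O)cc(O)cc1OC | starting material
2 | benzaldehyde | O=Cc1ccccc1 | starting material
3 | aldol adduct, 1-(2,4-dihydroxy-6-methoxyphenyl)-3-hydroxy-3-phenylpropan-1-one (racemic, not isolated) | COc1cc(O)cc(O)c1C(=O)CC(O)c1ccccc1 | intermediate
4 | cardamonin, (E)-2',4'-dihydroxy-6'-methoxychalcone | COc1cc(O)cc(O)c1C(=O)/C=C/c1ccccc1 | intermediate
5 | (S)-2-methylbutanoic acid | CC[C@H](C)C(=O)O | starting material
6 | O-[(S)-2-methylbutanoyl]-N,N'-dicyclohexylisourea (not isolated) | CC[C@H](C)C(=O)OC(=NC1CCCCC1)NC1CCCCC1 | intermediate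
7 | (S)-2-methylperoxybutanoic acid (not isolated) | CC[C@H](C)C(=O)OO | intermediate
8 | bis[(S)-2-methylbutanoyl] peroxide (S,S) | CC[C@H](C)C(=O)OOC(=O)[C@@H](C)CC | intermediate
9 | caesium 4'-phenoxide of cardamonin (not isolated) | COc1cc([O-])cc(O)c1C(=O)/C=C/c1ccccc1.[Cs+] | intermediate
10 | 3'-acyloxy dienone, keto tautomer of the target with sp3 C3'–H (configuration at C3' undefined, not isolated) | CC[C@H](C)C(=O)OC1C(=O)C=C(OC)C(C(=O)/C=C/c2ccccc2)=C1O | intermediate
11 | (E)-2',4'-dihydroxy-6'-methoxy-3'-[(S)-2-methylbutanoyloxy]chalcone | CC[C@H](C)C(=O)Oc1c(O)cc(OC)c(C(=O)/C=C/c2ccccc2)c1O | target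

**Total step count:** 3. **Longest linear sequence:** 2 (step 1 → step 3, or step 2 → step 3).

**Steps most likely to fail**

1. Step 3 (Proposed new method).
   - What may go wrong: the phenoxide oxygen may attack the acyl carbon, giving plain O-acylation with release of peracid, instead of carbon attacking the O–O bond. Attack through C5' may compete. Single-electron oxidation of the phenoxide may trigger decarboxylative breakdown of the peroxide.
   - The fallback uses known chemistry only, sets out from 4 and comes back at 11. It makes the C3'–O bond and the ester bond in separate operations under protecting-group control.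
   - Electrophilic iodination of 4 (NIS, MeCN, 0 °C) should give 3'-iodocardamonin F1.
   - Double protection (NaH, MOMCl, DMF, 0 °C) should give 3'-iodo-2',4'-bis(methoxymethoxy)-6'-methoxychalcone F2.
   - Miyaura borylation (B2pin2, Pd(OAc)2/SPhos, KOAc, dioxane, 80 °C) should give the 3'-pinacolboronate F3.
   - Oxidation (NaBO3·4H2O, THF/H2O, rt) should give 3'-hydroxy-2',4'-bis(methoxymethoxy)-6'-methoxychalcone F4.
   - Steglich esterification with 5 (EDC·HCl, DMAP, CH2Cl2, 0 °C → rt) should give its (S)-2-methylbutanoate F5.
   - Acetal cleavage (aq. HCl, THF/i-PrOH, rt) should release 11.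

2. Step 2.
   - What may go wrong: the di-sec-alkanoyl peroxide may decompose by radical-chain and ionic (carboxy-inversion) pathways during preparation, washing or storage. The activated acid may rearrange to N-acylurea. The second acylation may stay incomplete and leave peracid.
   - The fallback sets out from 5 and comes back at 10. The O–O bond is taken from a preformed, storable peracid instead of being built by double acylation of H2O2.
   - Coupling of 5 with purified mCPBA (DCC, CH2Cl2, 0 °C) should give (S)-2-methylbutanoyl 3-chlorobenzoyl peroxide F6. This is a mixed peroxide of the isolable type used for carboxy-inversion chemistry.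
   - Under the conditions of step 3, phenoxide 9 should attack the oxygen next to the alkanoyl group, because this expels the better leaving group 3-chlorobenzoate. That gives 10 and then 11.

3. Step 1.
   - What may go wrong: enolisation of the doubly deprotonated ketone may be suppressed, giving slow conversion. Benzaldehyde may be consumed by the Cannizzaro reaction. The chalcone may cyclise to the flavanone on acidification.
   - The fallback sets out from 1 and comes back at 4. The acidic 4-OH is masked so that only the chelated mono-phenoxide is present.
   - Selective alkylation (MOMCl, K2CO3, acetone, rt) should give 2'-hydroxy-6'-methoxy-4'-(methoxymethoxy)acetophenone F7.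
   - Claisen–Schmidt condensation with 2 (KOH, EtOH, rt) should give 2'-hydroxy-6'-methoxy-4'-(methoxymethoxy)chalcone F8.
   - Acetal cleavage (HCl, MeOH, 40 °C) should give 4.

**Further compounds**
F1 | step 3 | 3'-iodocardamonin, (E)-1-(2,4-dihydroxy-3-iodo-6-methoxyphenyl)-3-phenylprop-2-en-1-one | COc1cc(O)c(I)c(O)c1C(=O)/C=C/c1ccccc1
F2 | step 3 | (E)-3'-iodo-2',4'-bis(methoxymethoxy)-6'-methoxychalcone | COCOc1cc(OC)c(C(=O)/C=C/c2ccccc2)c(OCOC)c1I
F3 | step 3 | (E)-2',4'-bis(methoxymethoxy)-6'-methoxy-3'-(pinacolatoboryl)chalcone | COCOc1cc(OC)c(C(=O)/C=C/c2ccccc2)c(OCOC)c1B1OC(C)(C)C(C)(C)O1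
F4 | step 3 | (E)-3'-hydroxy-2',4'-bis(methoxymethoxy)-6'-methoxychalcone | COCOc1cc(OC)c(C(=O)/C=C/c2ccccc2)c(OCOC)c1O
F5 | step 3 | (E)-2',4'-bis(methoxymethoxy)-6'-methoxy-3'-[(S)-2-methylbutanoyloxy]chalcone | CC[C@H](C)C(=O)Oc1c(OCOC)cc(OC)c(C(=O)/C=C/c2ccccc2)c1OCOC
F6 | step 2 | (S)-2-methylbutanoyl 3-chlorobenzoyl peroxide | CC[C@H](C)C(=O)OOC(=O)c1cccc(Cl)c1
F7 | step 1 | 2'-hydroxy-6'-methoxy-4'-(methoxymethoxy)acetophenone | CC(=O)c1c(O)cc(OCOC)cc1OC
F8 | step 1 | (E)-2'-hydroxy-6'-methoxy-4'-(methoxymethoxy)chalcone | COCOc1cc(O)c(C(=O)/C=C/c2ccccc2)c(OC)c1
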